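**Retrosynthetic overview**
1. Target ⇐ double angeloylation coupled to an α-ketol 1,2-shift (six- to seven-membered ring expansion) of a hydrindene acetyl carbinol; this closes the seven-membered ring last and sets C6.
2. Acetyl carbinol ⇐ ketal hydrolysis and CBS reduction (sets C2) of a bicyclic enone.
3. Bicyclic enone ⇐ intramolecular Pauson–Khand reaction of an acyclic 1,7-enyne; the five- and six-membered rings form together and the tertiary carbinol relays its configuration to the quaternary carbon.
4. Enyne ⇐ catalytic asymmetric methallylboration of an α-ketal ketone ⇐ enolate alkylation of butanedione mono-ketal with a propargylic bromide (from 3-methylbut-1-yne and formaldehyde).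
5. Ring order: cyclopentenone and cyclohexane in one step, then cyclohexane → cycloheptanone.

Target as read from the SMILES: (2S,6S,8aR) in azulene numbering, angular methyl, C2–O and C6–O all on one face, both esters (Z) (angelates).

**Step 1**
Reactants: 1 butane-2,3-dione
Product: 2 3,3-dimethoxybutan-2-one
Conditions: HC(OMe)3 (1.1 equiv), MeOH, TsOH·H2O (1 mol%), rt
Reagents that add atoms: trimethyl orthoformate, COC(OC)OC; methanol, CO
Why: Acid-catalysed ketalisation with an orthoester stops at the mono-ketal because the second carbonyl is hindered and inductively deactivated by the new ketal, and it leaves a ketone with a single enolisable methyl group.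

**Step 2**
Reactants: 3 3-methylbut-1-yne
Product: 7 1-bromo-4-methylpent-2-yne, via lithium acetylide 4 (not isolated), via lithium alkoxide 5 (not isolated), via propargylic mesylate 6 (not isolated)
Conditions: n-BuLi, THF, −78 °C; (CH2O)n, −78 °C → rt; MsCl, −20 °C; LiBr, rt
Reagents that add atoms: formaldehyde (as paraformaldehyde), C=O; lithium bromide, [Li+].[Br-]
Why: Alkynyllithium addition to formaldehyde, O-sulfonylation of the lithium alkoxide and SN2 displacement by bromide are each fast for a primary propargylic system, so the volatile alcohol need not be isolated.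

**Step 3**
Reactants: 2 3,3-dimethoxybutan-2-one; 7 1-bromo-4-methylpent-2-yne
Product: 9 2,2-dimethoxy-8-methylnon-6-yn-3-one, via lithium enolate 8 (not isolated)
Conditions: LiN(i-Pr)2, THF, −78 °C; then 7, DMPU, −78 → 0 °C
Reagents that add atoms: none
Why: Kinetic enolate alkylation, in which the only enolisable position of 2 is the acetyl methyl and its lithium enolate displaces the primary propargylic bromide by SN2 (attack at the isopropyl-bearing alkyne carbon is hindered).

**Step 4**
Reactants: 10 (2-methylprop-2-en-1-yl)magnesium chloride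
Product: 12 diisopropyl (2-methylprop-2-en-1-yl)boronate, via magnesium borate complex 11 (not isolated)
Conditions: B(Oi-Pr)3, Et2O, −78 °C → rt; HCl (2 M in Et2O), 0 °C; filter, distil
Reagents that add atoms: triisopropyl borate, CC(C)OB(OC(C)C)OC(C)C
Why: Transmetallation of the Grignard reagent to boron gives the borate ate complex, and protonolysis of one alkoxide is the standard preparation of allyl diisopropyl boronates.

**Step 5**
Reactants: 9 2,2-dimethoxy-8-methylnon-6-yn-3-one; 12 diisopropyl (2-methylprop-2-en-1-yl)boronate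
Product: 14 (4S)-4-(1,1-dimethoxyethyl)-2,9-dimethyldec-1-en-7-yn-4-ol, via borate ester 13 (not isolated)
Conditions: 3,3'-dibromo-1,1'-bi-2-naphthol (15 mol%) of the handedness that gives the (4S) product, PhMe–PhCF3 3:1, −35 °C; aq. NaHCO3 work-up
Reagents that add atoms: none
Why: BINOL-catalysed asymmetric allylboration of a ketone through a closed chair transition state with the bulky ketal carbon equatorial, the catalyst-bound boronate selecting one carbonyl face to set the (4S)-carbinol; the catalyst hand is not assigned in advance.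

**Step 6**
Reactants: 14 (4S)-4-(1,1-dimethoxyethyl)-2,9-dimethyldec-1-en-7-yn-4-ol
Product: 15 (6S,7aS)-6-(1,1-dimethoxyethyl)-6-hydroxy-7a-methyl-3-(propan-2-yl)-1,4,5,6,7,7a-hexahydro-2H-inden-2-one (OH cis to the angular methyl)
Conditions: Co2(CO)8 (10 mol%), tetramethylthiourea (60 mol%), CO (1 atm), PhMe, 70 °C
Reagents that add atoms: carbon monoxide, [C-]#[O+]
Why: Intramolecular Pauson–Khand [2+2+1] reaction forms both carbocycles, the tetrasubstituted enone and the quaternary carbon at once, and in the chair-like alkene-insertion transition state the bulky dimethoxyethyl group is equatorial and the small OH axial, so the new angular methyl ends up 1,3-diaxial (cis) to OH and the carbinol relays its configuration to C7a (minor diastereomer removed by chromatography).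

**Step 7**
Reactants: 15 (6S,7aS)-6-(1,1-dimethoxyethyl)-6-hydroxy-7a-methyl-3-(propan-2-yl)-1,4,5,6,7,7a-hexahydro-2H-inden-2-one
Product: 16 (2S,6S,7aR)-6-(1,1-dimethoxyethyl)-7a-methyl-3-(propan-2-yl)-2,4,5,6,7,7a-hexahydro-1H-indene-2,6-diol
Conditions: (R)-1-methyl-3,3-diphenyltetrahydro-1H,3H-pyrrolo[1,2-c][1,3,2]oxazaborole ((R)-Me-CBS, 20 mol%), BH3·SMe2, THF, −20 °C; MeOH quench
Reagents that add atoms: none
Why: Corey–Bakshi–Shibata reduction, in which the enone binds the oxazaborolidine with the α-isopropyl alkenyl flank as the large group so that the (R)-catalyst delivers hydride to give the (2S)-allylic alcohol (OH cis to the angular methyl) under reagent control while the acetyl group is still masked as its ketal.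

**Step 8**
Reactants: 16 (2S,6S,7aR)-6-(1,1-dimethoxyethyl)-7a-methyl-3-(propan-2-yl)-2,4,5,6,7,7a-hexahydro-1H-indene-2,6-diol
Product: 17 1-[(2S,6S,7aR)-2,6-dihydroxy-7a-methyl-3-(propan-2-yl)-2,4,5,6,7,7a-hexahydro-1H-inden-6-yl]ethan-1-one
Conditions: pyridinium p-toluenesulfonate (20 mol%), acetone–H2O 10:1, rt
Reagents that add atoms: water, O
Why: Mild acid hydrolysis of an acyclic dimethyl ketal, which is far more labile than the allylic alcohol is towards ionisation at this acidity, unmasks the tertiary α-ketol without touching a stereocenter.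

**Step 9**
Reactants: 17 1-[(2S,6S,7aR)-2,6-dihydroxy-7a-methyl-3-(propan-2-yl)-2,4,5,6,7,7a-hexahydro-1H-inden-6-yl]ethan-1-one; 18 (2Z)-2-methylbut-2-enoic acid (angelic acid)
Product: 22 (2S,6S,8aR)-6,8a-dimethyl-7-oxo-3-(propan-2-yl)-1,2,4,5,6,7,8,8a-octahydroazulene-2,6-diyl bis[(2Z)-2-methylbut-2-enoate], via angelic anhydride 19 (not isolated), via mono-angelate 20 (not isolated), via ring-expanded alcohol 21 (not isolated)
Conditions: 18 (6 equiv), N,N'-dicyclohexylcarbodiimide (3 equiv), CH2Cl2, 0 °C → rt, filter; then 17, Sc(OTf)3 (10 mol%), 2,6-di-tert-butyl-4-methylpyridine (20 mol%), MeCN–CH2Cl2, −20 °C → rt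
Reagents that add atoms: none
Why: Proposed new method: an acylative α-ketol ring expansion in which Sc(OTf)3 first catalyses esterification of the secondary allylic alcohol (giving 20) and then, as a chelate of the syn-periplanar O=C–C–OH unit, the reversible 1,2-shift of ring carbon C5 from C6 to the acetyl carbon, an equilibrium that alone does not favour the seven-membered ketol but is drained because the axial, 1,3-diaxially flanked tertiary OH of 20 (and the more hindered regioisomeric ketol from C7 migration) is acylated far more slowly by the α-branched anhydride than the methyl carbinol of 21, so Curtin–Hammett trapping gives the α-acyloxy ketone irreversibly, with the chelate keeping the former acetyl oxygen on the face of the old axial OH and hence of the angular methyl (6S); the closest known reactions are the Lewis-acid-catalysed α-ketol (acyloin) rearrangement, as in steroid D-ring homologation, and the metal-triflate-catalysed acylation of tertiary alcohols with anhydrides, which have not been coupled to drive a six-to-seven ring expansion.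

**Compound list**
1 | butane-2,3-dione | CC(=O)C(C)=O | starting material
2 | 3,3-dimethoxybutan-2-one | CC(=O)C(C)(OC)OC | intermediate
3 | 3-methylbut-1-yne | CC(C)C#C | starting material
4 | lithium 3-methylbut-1-yn-1-ide | [Li]C#CC(C)C | intermediate
5 | lithium 4-methylpent-2-yn-1-olate | [Li]OCC#CC(C)C | intermediate
6 | 4-methylpent-2-yn-1-yl methanesulfonate | CC(C)C#CCOS(C)(=O)=O | intermediate
7 | 1-bromo-4-methylpent-2-yne | CC(C)C#CCBr | intermediate
8 | lithium 3,3-dimethoxybut-1-en-2-olate | [Li]OC(=C)C(C)(OC)OC | intermediate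
9 | 2,2-dimethoxy-8-methylnon-6-yn-3-one | CC(C)C#CCCC(=O)C(C)(OC)OC | intermediate
10 | (2-methylprop-2-en-1-yl)magnesium chloride | CC(=C)C[Mg]Cl | starting material
11 | chloromagnesium triisopropoxy(2-methylprop-2-en-1-yl)borate | CC(=C)C[B-](OC(C)C)(OC(C)C)OC(C)C.[Mg+]Cl | intermediate
12 | diisopropyl (2-methylprop-2-en-1-yl)boronate | CC(=C)CB(OC(C)C)OC(C)C | intermediate
13 | (4S)-4-(1,1-dimethoxyethyl)-2,9-dimethyldec-1-en-7-yn-4-yl diisopropyl borate | C=C(C)C[C@](OB(OC(C)C)OC(C)C)(C(C)(OC)OC)CCC#CC(C)C | intermediate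
14 | (4S)-4-(1,1-dimethoxyethyl)-2,9-dimethyldec-1-en-7-yn-4-ol | C=C(C)C[C@](O)(C(C)(OC)OC)CCC#CC(C)C | intermediate
15 | (6S,7aS)-6-(1,1-dimethoxyethyl)-6-hydroxy-7a-methyl-3-(propan-2-yl)-1,4,5,6,7,7a-hexahydro-2H-inden-2-one | O=C1C[C@]2(C)C[C@](O)(C(C)(OC)OC)CCC2=C1C(C)C | intermediate
16 | (2S,6S,7aR)-6-(1,1-dimethoxyethyl)-7a-methyl-3-(propan-2-yl)-2,4,5,6,7,7a-hexahydro-1H-indene-2,6-diol | O[C@H]1C[C@]2(C)C[C@](O)(C(C)(OC)OC)CCC2=C1C(C)C | intermediate
17 | 1-[(2S,6S,7aR)-2,6-dihydroxy-7a-methyl-3-(propan-2-yl)-2,4,5,6,7,7a-hexahydro-1H-inden-6-yl]ethan-1-one | O[C@H]1C[C@]2(C)C[C@](O)(C(C)=O)CCC2=C1C(C)C | intermediate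
18 | (2Z)-2-methylbut-2-enoic acid (angelic acid) | C/C=C(/C)C(=O)O | starting material
19 | (2Z)-2-methylbut-2-enoic anhydride (angelic anhydride) | C/C=C(/C)C(=O)OC(=O)/C(C)=C\C | intermediate
20 | (2S,6S,7aR)-6-acetyl-6-hydroxy-7a-methyl-3-(propan-2-yl)-2,4,5,6,7,7a-hexahydro-1H-inden-2-yl (2Z)-2-methylbut-2-enoate | C/C=C(/C)C(=O)O[C@H]1C[C@]2(C)C[C@](O)(C(C)=O)CCC2=C1C(C)C | intermediate
21 | (2S,6S,8aR)-6-hydroxy-6,8a-dimethyl-7-oxo-3-(propan-2-yl)-1,2,4,5,6,7,8,8a-octahydroazulen-2-yl (2Z)-2-methylbut-2-enoate | C/C=C(/C)C(=O)O[C@H]1C[C@]2(C)CC(=O)[C@@](C)(O)CCC2=C1C(C)C | intermediate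
22 | (2S,6S,8aR)-6,8a-dimethyl-7-oxo-3-(propan-2-yl)-1,2,4,5,6,7,8,8a-octahydroazulene-2,6-diyl bis[(2Z)-2-methylbut-2-enoate] | C/C=C(/C)C(=O)O[C@H]1C[C@]2(C)CC(=O)[C@@](C)(OC(=O)/C(C)=C\C)CCC2=C1C(C)C | target

**Totals**
Total step count: 9. Longest linear sequence: 7 steps (1, 3, 5, 6, 7, 8, 9 from butane-2,3-dione; equally 2, 3, 5–9 from 3-methylbut-1-yne).

**Three steps most likely to fail**

Step 9 (the proposed new step). It can fail through direct acylation of the six-ring tertiary alcohol, migration of the wrong ring carbon, or Lewis-acid ionisation of the allylic ester. The fallback uses known chemistry only, sets out from 17 and comes back at 22. The secondary alcohol of 17 is acylated with 19 (Et3N, cat. DMAP, CH2Cl2, 0 °C) and 20 is isolated. Periodate cleavage of the tertiary α-ketol (NaIO4, THF–H2O) removes the acetyl group and gives the hydrindenone angelate F1. Sc(OTf)3-catalysed homologation with diazoethane (−78 °C) is irreversible and inserts CH(CH3) on the less hindered side, away from the quaternary carbon, to give the 6-methylcycloheptanone F2 as a C6 epimer mixture. Thermodynamic enol silylation (Me3SiI, (Me3Si)2NH) gives the silyl enol ether F3. Rubottom oxidation (dimethyldioxirane, then dilute acid) gives 21 together with the C6 epimer F4, which is removed by chromatography; the facial selectivity of this oxidation is not controlled by the substrate. Finally 21 is acylated with 19 (Sc(OTf)3, −20 °C) to give 22.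

Step 6 (Pauson–Khand). A 1,7-enyne with a 1,1-disubstituted alkene and a branched alkyne substituent is a slow substrate. The fallback sets out from 14 and comes back at 15, replacing the cobalt cycloaddition by an early-metal reductive cyclisation and carbonylation, which needs the alcohol masked. Silylation (Me3SiOTf, 2,6-lutidine, CH2Cl2, −78 °C) gives the trimethylsilyl ether F5. Cp2Ti(CO)2 (10 mol%) under CO (1.2 atm) in PhMe at 90 °C gives the silylated enone F6. K2CO3 in MeOH then frees 15.

Step 5 (asymmetric methallylboration). The ketone is flanked by a quaternary ketal carbon, so rate and enantioselectivity are uncertain. The fallback sets out from 9 and comes back at 14, replacing asymmetric catalysis by resolution. Direct addition of 10 (THF, −78 °C) gives the racemic alcohol F7, and preparative chiral SFC delivers the (4S)-enantiomer 14.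

**Further compounds**
F1 | step 9 | (2S,7aR)-7a-methyl-6-oxo-3-(propan-2-yl)-2,4,5,6,7,7a-hexahydro-1H-inden-2-yl (2Z)-2-methylbut-2-enoate | C/C=C(/C)C(=O)O[C@H]1C[C@]2(C)CC(=O)CCC2=C1C(C)C
F2 | step 9 | (2S,8aR)-6,8a-dimethyl-7-oxo-3-(propan-2-yl)-1,2,4,5,6,7,8,8a-octahydroazulen-2-yl (2Z)-2-methylbut-2-enoate (C6 epimer mixture) | C/C=C(/C)C(=O)O[C@H]1C[C@]2(C)CC(=O)C(C)CCC2=C1C(C)C
F3 | step 9 | (2S,8aR)-6,8a-dimethyl-3-(propan-2-yl)-7-[(trimethylsilyl)oxy]-1,2,4,5,8,8a-hexahydroazulen-2-yl (2Z)-2-methylbut-2-enoate | C/C=C(/C)C(=O)O[C@H]1C[C@]2(C)CC(O[Si](C)(C)C)=C(C)CCC2=C1C(C)C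
F4 | step 9 | (2S,6R,8aR)-6-hydroxy-6,8a-dimethyl-7-oxo-3-(propan-2-yl)-1,2,4,5,6,7,8,8a-octahydroazulen-2-yl (2Z)-2-methylbut-2-enoate | C/C=C(/C)C(=O)O[C@H]1C[C@]2(C)CC(=O)[C@](C)(O)CCC2=C1C(C)C
F5 | step 6 | {[(4S)-4-(1,1-dimethoxyethyl)-2,9-dimethyldec-1-en-7-yn-4-yl]oxy}trimethylsilane | C=C(C)C[C@](O[Si](C)(C)C)(C(C)(OC)OC)CCC#CC(C)C
F6 | step 6 | (6S,7aS)-6-(1,1-dimethoxyethyl)-7a-methyl-3-(propan-2-yl)-6-[(trimethylsilyl)oxy]-1,4,5,6,7,7a-hexahydro-2H-inden-2-one | O=C1C[C@]2(C)C[C@](O[Si](C)(C)C)(C(C)(OC)OC)CCC2=C1C(C)C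
F7 | step 5 | rac-4-(1,1-dimethoxyethyl)-2,9-dimethyldec-1-en-7-yn-4-ol | C=C(C)CC(O)(C(C)(OC)OC)CCC#CC(C)C
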